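**Retrosynthetic overview**
1. Target ⇐ double angeloylation of a 3,9‑diol 8‑acetate; the C9 carbinol comes from an α,β‑epoxy ketone and the 1,10‑oxirane from a hemiketal‑directed epoxidation.
2. The ten‑membered carbocycle and a C3–O–C9 dihydropyran bridge are closed together by an intramolecular hetero‑Diels–Alder reaction between a C3 epoxy aldehyde and a C9 ethoxydiene (bonds C2–C3 and O–C9).
3. The diene (C9, C10, C14, C1, C2) comes from tiglic aldehyde acetal, used as a metalated alkoxydiene (acyl‑anion equivalent) that adds to a C8 aldehyde.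
4. The C3–C8 fragment with C4, C5 and C7 comes from (S)‑carvone: epoxidation, α'‑hydroxylation, α‑ketol cleavage.
5. Ring order: 4,5‑oxirane (on the carvone ring) → relay lactone/lactol → carbocycle + pyran in one operation → 1,10‑oxirane; the pyran bridge is opened in the reduction.

Assumption: the SMILES is read as (1R,3S,4S,5S,7R,8S,9S,10R) with both oxiranes cis‑fused to the ring (C2/C9 cis, C3/C6 cis); from 14 on, names use germacrane numbering (ring C1–C10, isopropenyl on C7, C14 on C10, C15 on C4), β is the face carrying the isopropenyl group in the flat ring drawing, and "x,y‑epoxy" is an oxygen bridging Cx and Cy.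

**Route**

Step 1
Reactants: 1 (S)-(+)-carvone
Product: 2 (1S,4S,6S)-1-methyl-4-(prop-1-en-2-yl)-7-oxabicyclo[4.1.0]heptan-2-one (carvone oxide; oxirane trans to isopropenyl)
Conditions: 30% H2O2, NaOH (cat.), MeOH, 0 °C
Reagents that add atoms: hydrogen peroxide OO
Why: Weitz–Scheffer nucleophilic epoxidation; hydroperoxide adds axially to the enone β‑carbon anti to the isopropenyl group, so the oxirane forms trans to it and sets C4 and C5 of the target relative to C7.

Step 2
Reactants: 2 carvone oxide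
Product: 4 (1S,3R,4R,6S)-3-hydroxy-1-methyl-4-(prop-1-en-2-yl)-7-oxabicyclo[4.1.0]heptan-2-one, via potassium enolate 3 (not isolated)
Conditions: KN(SiMe3)2, THF, −78 °C; then 2-(phenylsulfonyl)-3-phenyloxaziridine, −78 °C; AcOH
Reagents that add atoms: 2-(phenylsulfonyl)-3-phenyloxaziridine O=S(=O)(c1ccccc1)N1OC1c1ccccc1
Why: Davis enolate hydroxylation at the only enolisable α‑carbon (future C8); the hydroxyl enters trans to isopropenyl, but this centre is erased in step 3.

Step 3
Reactants: 4 α‑hydroxy ketone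
Product: 5 methyl (2S,3S)-3-[(2R)-2-formyl-3-methylbut-3-en-1-yl]-2-methyloxirane-2-carboxylate
Conditions: Pb(OAc)4, MeOH–benzene (1:1), 0 °C
Reagents that add atoms: methanol CO
Why: Criegee‑type lead tetraacetate cleavage of an α‑ketol in methanol gives the methyl ester from the ketone carbon (future C3) and the aldehyde from the carbinol carbon (future C8); the oxirane and C7 are untouched.

Step 4
Reactants: 6 tiglic aldehyde ((E)-2-methylbut-2-enal)
Product: 7 (E)-1,1-diethoxy-2-methylbut-2-ene
Conditions: HC(OEt)3, NH4NO3 (cat.), EtOH, rt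
Reagents that add atoms: triethyl orthoformate CCOC(OCC)OCC
Why: Acid‑catalysed acetalisation with the orthoformate as water scavenger; no stereocentre is formed.

Step 5
Reactants: 5 aldehyde ester; 7 acetal
Product: 11 (1S,4S,5R,7S)-4-[(1E)-1-ethoxy-2-methylbuta-1,3-dien-1-yl]-1-methyl-5-(prop-1-en-2-yl)-3,8-dioxabicyclo[5.1.0]octan-2-one, via ethoxydiene 8 (not isolated), via potassium dienide 9 (not isolated), via potassium alkoxide 10 (not isolated)
Conditions: 7, n-BuLi/t-BuOK (2 equiv each), THF, −95 °C; then 5, −95 °C; then 0 °C; AcOH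
Reagents that add atoms: none
Why: Venturello‑type 1,4‑elimination and α‑metalation of the unsaturated acetal gives an acyl‑anion equivalent that adds to the aldehyde in the Felkin–Anh sense (isopropenyl as the large group, nucleophile anti to it), which sets C8; the alkoxide then lactonises onto the neighbouring methyl ester, a seven‑membered closure helped by the cis‑oxirane.

Step 6
Reactants: 11 lactone
Product: 12 (1S,4S,5R,7S)-4-[(1E)-1-ethoxy-2-methylbuta-1,3-dien-1-yl]-1-methyl-5-(prop-1-en-2-yl)-3,8-dioxabicyclo[5.1.0]octan-2-ol (lactol; anomer mixture)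
Conditions: i-Bu2AlH, CH2Cl2, −78 °C; Rochelle salt work-up
Reagents that add atoms: none
Why: Half‑reduction of a lactone to the lactol with DIBAL‑H at low temperature (stable tetrahedral aluminate); the enol ether, oxirane and olefins are inert.

Step 7
Reactants: 12 lactol
Product: 14 9α-ethoxy-3β,9β:4α,5α-diepoxygermacra-1(10),11-dien-8β-ol (bridged ketal; C1=C10 is Z inside the dihydropyran), via hydroxy aldehyde 13 (not isolated)
Conditions: ZnCl2 (1.5 equiv), 4 Å MS, THF–toluene, 0.002 M, slow addition of 12, 0 °C → rt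
Reagents that add atoms: none
Why: Proposed new method: a bridging intramolecular hetero‑Diels–Alder reaction (asynchronous [4+2], or vinylogous Mukaiyama aldol followed by oxocarbenium capture) in which ZnCl2 chelates the aldehyde and oxirane oxygens of 13, the nucleophilic diene terminus C2 attacks C3 anti to C5 of the chelate (sets 3S, with C2 antiperiplanar to C5 as the forming ring allows) and the carbonyl oxygen closes onto C9, so the ten‑membered carbocycle and the dihydropyran (which locks C1=C10 as Z) form in one operation; the lactol releases the aldehyde next to C9 and the five‑atom tether matches that of type 2 intramolecular Diels–Alder reactions giving bicyclo[5.3.1]undecenes; closest known reaction types are the chelation‑controlled ZnCl2‑ or MgBr2‑mediated cyclocondensation of alkoxydienes with α‑oxygenated aldehydes, the type 2 intramolecular Diels–Alder reaction and medium‑ring closure by intramolecular vinylogous Mukaiyama aldol reaction.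

Step 8
Reactants: 14 bridged ketal
Product: 15 8β-acetoxy-9α-ethoxy-3β,9β:4α,5α-diepoxygermacra-1(10),11-diene
Conditions: Ac2O, DMAP (cat.), pyridine, CH2Cl2, 0 °C → rt
Reagents that add atoms: acetic anhydride CC(=O)OC(C)=O
Why: DMAP‑catalysed acetylation of the only free hydroxyl; the ketal and oxirane are base‑stable and no stereocentre changes.

Step 9
Reactants: 15 ketal acetate
Product: 16 8β-acetoxy-3β,9β:4α,5α-diepoxygermacra-1(10),11-dien-9α-ol (bridged hemiketal)
Conditions: PPTS (cat.), acetone–H2O (10:1), 0 °C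
Reagents that add atoms: water O
Why: Mild acid hydrolysis of the allylic mixed ketal through the 2H‑pyranyl oxocarbenium ion; water can only enter on the exo (α) position at C9, and the transannular hemiketal is the stable form of the δ‑hydroxy Z‑enone.

Step 10
Reactants: 16 hemiketal
Product: 17 8β-acetoxy-1β,10β:3β,9β:4α,5α-triepoxygermacr-11-en-9α-ol
Conditions: VO(acac)2 (5 mol %), t-BuOOH (decane), CH2Cl2, 0 °C → rt
Reagents that add atoms: tert-butyl hydroperoxide CC(C)(C)OO
Why: Sharpless–Michaelson vanadium‑catalysed hydroxyl‑directed epoxidation; the tertiary hemiketal hydroxyl sits on the exo face of the rigid bicycle and delivers the peroxide to the same face of C1=C10, anti to the C4–C8 bridge, which sets C1 and C10, while the isopropenyl group has no directing hydroxyl and is left.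

Step 11
Reactants: 17 epoxy hemiketal
Product: 19 8β-acetoxy-1β,10β:4α,5α-diepoxygermacr-11-ene-3β,9β-diol, via epoxy ketone 18 (not isolated)
Conditions: Zn(BH4)2, Et2O, −20 °C
Reagents that add atoms: none
Why: Chelation‑controlled Zn(BH4)2 reduction of the α,β‑epoxy ketone that is in equilibrium with the hemiketal gives the erythro epoxy alcohol; hydride enters the carbonyl face opposite the transannular C3 hydroxyl, which gives the 9β (9S) alcohol, and the acetate and oxiranes are not reduced.

Step 12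
Reactants: 19 diol
Product: 20 (1R,3S,4S,5S,7R,8S,9S,10R)-8β-acetoxy-3β,9β-bis(angeloyloxy)-1β,10β:4α,5α-diepoxygermacr-11-ene (target)
Conditions: angelic acid, 2,4,6-trichlorobenzoyl chloride, Et3N, toluene, rt; then 19, 75 °C (no DMAP)
Reagents that add atoms: angelic acid C/C=C(/C)C(=O)O
Why: Yamaguchi‑type mixed‑anhydride esterification run without DMAP acylates hindered secondary alcohols with angelic acid without Z‑to‑E isomerisation; both hydroxyls are esterified and no stereocentre changes.

**Compound list**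
1 | (S)-(+)-carvone, (5S)-2-methyl-5-(prop-1-en-2-yl)cyclohex-2-en-1-one | C=C(C)[C@H]1CC=C(C)C(=O)C1 | starting material
2 | (1S,4S,6S)-1-methyl-4-(prop-1-en-2-yl)-7-oxabicyclo[4.1.0]heptan-2-one | C=C(C)[C@H]1C[C@@H]2O[C@]2(C)C(=O)C1 | intermediate
3 | potassium enolate of 2 (enolate towards the CH2 carbon) | C=C(C)[C@H]1C[C@@H]2O[C@]2(C)C([O-])=C1.[K+] | intermediate
4 | (1S,3R,4R,6S)-3-hydroxy-1-methyl-4-(prop-1-en-2-yl)-7-oxabicyclo[4.1.0]heptan-2-one | C=C(C)[C@H]1C[C@@H]2O[C@]2(C)C(=O)[C@@H]1O | intermediate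
5 | methyl (2S,3S)-3-[(2R)-2-formyl-3-methylbut-3-en-1-yl]-2-methyloxirane-2-carboxylate | C=C(C)[C@H](C=O)C[C@@H]1O[C@]1(C)C(=O)OC | intermediate
6 | tiglic aldehyde, (E)-2-methylbut-2-enal | C/C=C(\C)C=O | starting material
7 | (E)-1,1-diethoxy-2-methylbut-2-ene | C/C=C(\C)C(OCC)OCC | intermediate
8 | (1E)-1-ethoxy-2-methylbuta-1,3-diene | C=C/C(C)=C/OCC | intermediate
9 | [(1Z)-1-ethoxy-2-methylbuta-1,3-dien-1-yl]potassium (K cis to vinyl) | C=C/C(C)=C(\[K])OCC | intermediate
10 | potassium alkoxide of methyl (2S,3S)-3-[(2R,3S,4E)-4-ethoxy-3-hydroxy-5-methyl-2-(prop-1-en-2-yl)hepta-4,6-dien-1-yl]-2-methyloxirane-2-carboxylate | C=C(C)[C@H]([C@H]([O-])/C(OCC)=C(C)\C=C)C[C@@H]1O[C@]1(C)C(=O)OC.[K+] | intermediate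
11 | (1S,4S,5R,7S)-4-[(1E)-1-ethoxy-2-methylbuta-1,3-dien-1-yl]-1-methyl-5-(prop-1-en-2-yl)-3,8-dioxabicyclo[5.1.0]octan-2-one | C=C(C)[C@H]1C[C@@H]2O[C@]2(C)C(=O)O[C@@H]1/C(OCC)=C(C)\C=C | intermediate
12 | corresponding lactol, 3,8-dioxabicyclo[5.1.0]octan-2-ol (anomer mixture) | C=C(C)[C@H]1C[C@@H]2O[C@]2(C)C(O)O[C@@H]1/C(OCC)=C(C)\C=C | intermediate
13 | (2S,3S)-3-[(2R,3S,4E)-4-ethoxy-3-hydroxy-5-methyl-2-(prop-1-en-2-yl)hepta-4,6-dien-1-yl]-2-methyloxirane-2-carbaldehyde | C=C(C)[C@H]([C@H](O)/C(OCC)=C(C)\C=C)C[C@@H]1O[C@]1(C)C=O | intermediate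
14 | 9α-ethoxy-3β,9β:4α,5α-diepoxygermacra-1(10),11-dien-8β-ol (bridged ketal) | C=C(C)[C@H]1C[C@@H]2O[C@]2(C)[C@@H]3CC=C(C)[C@@](OCC)(O3)[C@H]1O | intermediate
15 | 8β-acetoxy-9α-ethoxy-3β,9β:4α,5α-diepoxygermacra-1(10),11-diene | C=C(C)[C@H]1C[C@@H]2O[C@]2(C)[C@@H]3CC=C(C)[C@@](OCC)(O3)[C@H]1OC(C)=O | intermediate
16 | 8β-acetoxy-3β,9β:4α,5α-diepoxygermacra-1(10),11-dien-9α-ol (bridged hemiketal) | C=C(C)[C@H]1C[C@@H]2O[C@]2(C)[C@@H]3CC=C(C)[C@@](O)(O3)[C@H]1OC(C)=O | intermediate
17 | 8β-acetoxy-1β,10β:3β,9β:4α,5α-triepoxygermacr-11-en-9α-ol | C=C(C)[C@H]1C[C@@H]2O[C@]2(C)[C@@H]3C[C@H]4O[C@@]4(C)[C@@](O)(O3)[C@H]1OC(C)=O | intermediate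
18 | 8β-acetoxy-1β,10β:4α,5α-diepoxy-3β-hydroxygermacr-11-en-9-one | C=C(C)[C@H]1C[C@@H]2O[C@]2(C)[C@@H](O)C[C@H]2O[C@@]2(C)C(=O)[C@H]1OC(C)=O | intermediate
19 | 8β-acetoxy-1β,10β:4α,5α-diepoxygermacr-11-ene-3β,9β-diol | C=C(C)[C@H]1C[C@@H]2O[C@]2(C)[C@@H](O)C[C@H]2O[C@@]2(C)[C@@H](O)[C@H]1OC(C)=O | intermediate
20 | (1R,3S,4S,5S,7R,8S,9S,10R)-8β-acetoxy-3β,9β-bis(angeloyloxy)-1β,10β:4α,5α-diepoxygermacr-11-ene | C=C(C)[C@H]1C[C@@H]2O[C@]2(C)[C@@H](OC(=O)/C(C)=C\C)C[C@H]2O[C@@]2(C)[C@@H](OC(=O)/C(C)=C\C)[C@H]1OC(C)=O | target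

**Totals and risks**

Total step count: 12. Longest linear sequence: 11 steps (from (S)-carvone: steps 1–3 and 5–12).

The three steps most likely to fail are steps 7, 5 and 12.

Step 7 (no cyclisation, the wrong C3 epimer, or ionisation of the lactol instead of aldehyde release). The fallback sets out from lactol 12 and comes back at hemiketal 16, closing the ring at C1–C2 by olefin metathesis instead of at C2–C3 by cycloaddition. The lactol is opened with vinylmagnesium bromide (CH2=CHMgBr, MgBr2·OEt2, THF, −78 °C); chelation between the aldehyde and oxirane oxygens gives the same C3 configuration and the vinyl carbinol diol F1. Ring‑closing metathesis of F1 with the second‑generation Grubbs catalyst, (H2IMes)(PCy3)Cl2Ru=CHPh, in dilute toluene joins the C3 vinyl group to the terminal vinyl of the dienol ether and gives the macrocyclic ethoxydiene diol F2. Mild aqueous acid (PPTS, acetone–water) protonates C2 of the dienol ether, and the C3 hydroxyl closes onto C9 to give the hemiketal diol F3. Selective acetylation of the secondary C8 hydroxyl (Ac2O, pyridine, 0 °C; the tertiary hemiketal hydroxyl does not react) gives 16.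

Step 5 (enolisation of the sensitive aldehyde 5 by the potassium reagent, metalation at the diene methyl, attack on the ester, or no lactonisation). The fallback sets out from 5 and 7 and comes back at bridged ketal 14; the nucleophile is made by tin–lithium exchange and the C8 oxygen is carried as a silyl ether instead of the relay lactone. The potassium dienide 9 made from 7 is quenched with Bu3SnCl to give the dienylstannane F4. F4 is treated with n-BuLi (THF, −78 °C) and then anhydrous CeCl3; the non‑basic dienylcerium reagent adds to 5, and Et3SiOTf/2,6‑lutidine in the same flask gives the silyl ether ester F5. i-Bu2AlH (CH2Cl2, −78 °C) reduces the glycidic ester to the silyloxy epoxy aldehyde F6. F6 is cyclised with ZnCl2 as in step 7 to the silylated bridged ketal F7, and Bu4NF (THF, 0 °C) frees the C8 hydroxyl to give 14.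

Step 12 (slow acylation of two hindered alcohols, angelate‑to‑tiglate isomerisation, or acetyl migration from O8 to O9 on prolonged heating with base). The fallback sets out from diol 19 and comes back at 20; the Z double bonds are built on the esters instead of being carried in the acid. 19 is esterified with 2-[bis(2,2,2-trifluoroethoxy)phosphoryl]propanoic acid (DCC, DMAP, CH2Cl2, 0 °C) to give the bis(phosphonopropionate) F8. Double Still–Gennari olefination of F8 (KN(SiMe3)2, 18‑crown‑6, THF, −78 °C, then acetaldehyde) gives the two (Z)-2-methylbut-2-enoates, that is 20.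

**Further compounds**
F1 | step 7 | vinyl carbinol diol (seco compound: C3 and C8 hydroxyls free, vinyl on C3, ethoxydiene on C8, C3 as in the target) | C=C(C)[C@H]([C@H](O)/C(OCC)=C(C)\C=C)C[C@@H]1O[C@]1(C)[C@@H](O)C=C
F2 | step 7 | macrocyclic ethoxydiene diol, 9-ethoxy-4α,5α-epoxygermacra-1(2),9(10),11-triene-3β,8β-diol (both ring olefins cis in the ring) | C=C(C)[C@H]1C[C@@H]2O[C@]2(C)[C@@H](O)/C=C\C(C)=C(\OCC)[C@H]1O
F3 | step 7 | hemiketal diol, 3β,9β:4α,5α-diepoxygermacra-1(10),11-diene-8β,9α-diol | C=C(C)[C@H]1C[C@@H]2O[C@]2(C)[C@@H]3CC=C(C)[C@@](O)(O3)[C@H]1O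
F4 | step 5 | tributyl[(1Z)-1-ethoxy-2-methylbuta-1,3-dien-1-yl]stannane (tin cis to vinyl) | C=C/C(C)=C(\[Sn](CCCC)(CCCC)CCCC)OCC
F5 | step 5 | methyl (2S,3S)-3-[(2R,3S,4E)-4-ethoxy-5-methyl-2-(prop-1-en-2-yl)-3-(triethylsilyloxy)hepta-4,6-dien-1-yl]-2-methyloxirane-2-carboxylate | C=C(C)[C@H]([C@H](O[Si](CC)(CC)CC)/C(OCC)=C(C)\C=C)C[C@@H]1O[C@]1(C)C(=O)OC
F6 | step 5 | (2S,3S)-3-[(2R,3S,4E)-4-ethoxy-5-methyl-2-(prop-1-en-2-yl)-3-(triethylsilyloxy)hepta-4,6-dien-1-yl]-2-methyloxirane-2-carbaldehyde | C=C(C)[C@H]([C@H](O[Si](CC)(CC)CC)/C(OCC)=C(C)\C=C)C[C@@H]1O[C@]1(C)C=O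
F7 | step 5 | 8-O-triethylsilyl ether of bridged ketal 14 | C=C(C)[C@H]1C[C@@H]2O[C@]2(C)[C@@H]3CC=C(C)[C@@](OCC)(O3)[C@H]1O[Si](CC)(CC)CC
F8 | step 12 | 3,9-bis{2-[bis(2,2,2-trifluoroethoxy)phosphoryl]propanoate} of diol 19 (phosphonate α-carbons unassigned) | C=C(C)[C@H]1C[C@@H]2O[C@]2(C)[C@@H](OC(=O)C(C)P(=O)(OCC(F)(F)F)OCC(F)(F)F)C[C@H]2O[C@@]2(C)[C@@H](OC(=O)C(C)P(=O)(OCC(F)(F)F)OCC(F)(F)F)[C@H]1OC(C)=O
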